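Compound numbers used throughout are those of the steps and of the compound list after step 12. Flavonol atoms carry the usual flavone numbers (O1, C2–C8a, ring B at C2). The six carbons of the dihydrochalcone ring are D1–D6 (D1 bears the bridging CH2), and its 4-hydroxyphenyl ring is ring E.

## Analysis of the target

4'''-Hydroxytrianguletin (27) is a hybrid of two polyphenols. A kaempferide unit (rings A and C fused as a 4H-chromen-4-one, ring B a 4-methoxyphenyl group at C2) is joined through a single CH2 at C8 to D1 of a benzene ring with no hydrogen left on it. Ring D carries, in order, the bridge (D1), OH (D2), a 3-(4-hydroxyphenyl)propanoyl group (D3), OH (D4), CH3 (D5) and OCH3 (D6). There is no stereocentre and no double-bond geometry, so every selectivity question is one of regiochemistry: C8 against C6 on ring A, and the order of six different substituents on ring D. The sensitive parts are six free phenols that oxidise easily under base, a 3-hydroxy-4-pyranone that chelates metals and absorbs strongly in the near UV, and an aryl ketone flanked by two hydroxyls that is open to oxidative cleavage by peroxide. Two methyl ethers (C4' and D6) must survive while all other oxygens end free, so the protecting groups have to be removable without touching O–CH3. The hard part is a benzene ring with three oxygens of which exactly one is methylated, next to a methyl group and a bulky benzylic substituent. The route rests on ring D splitting into a four-carbon vinylketene (D2, D1, D6, D5, carrying the future hydroxyl, the bridge, the methoxyl and the methyl) and a two-carbon oxygenated alkyne (D3, D4), while rings A, B and C with all their oxygens come from kaempferide (1).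

## Retrosynthetic reasoning

**27 to 26.** The last cut removes three O–benzyl bonds at O3, O5 and O7. Benzyl is the one ether that withstands everything before it (borane, oxidant, acid chloride formation, amine base, heating at 110 °C, fluoride, dry acid) and falls to hydrogenolysis, which leaves both methyl ethers and the ketone alone.

**26 to 23 and 24.** The D3–C(=O) bond is cut next. In 23, D3 is the only ring D carbon that bears hydrogen; it lies between two hydroxyls and para to the methoxyl, the classic site of a Houben–Hoesch acylation. Nitrile 24 delivers the chain and ring E in one piece with its phenol unprotected. A light-driven acyl shift from a D2 ester was considered and set aside: the tribenzylated chromenone would take up most of the light, and 3-benzyloxy-2-arylchromenones react photochemically at their benzylic CH2.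

**23 to 22.** The O–Si bond at D4 is cut; the silyl group is only the handle the alkyne needed. Because D2 and D4 both end as free hydroxyls, which of the two carried silicon has no bearing on the target.

**22 to 13 and 17 (key disconnection).** The D2–D3 and D4–D5 bonds are cut, which takes ring D apart into cyclobutenone 13 and siloxyalkyne 17. Nowhere else does a cut of ring D give two pieces that each carry their substituents in a fixed order: 13 holds bridge, methoxyl and methyl on three neighbouring carbons, and 17 brings the second oxygen and the one unsubstituted carbon. The forward reaction must open 13 to vinylketene 18, add 17 with the CH carbon on the ketene carbon, and close the six-membered ring.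

**17 to 14.** The C–O bond of the ynol ether is cut back to acetylene (14); the forward step is oxidation of the lithium acetylide and silylation on oxygen.

**13 to 7 and 10.** The four-membered ring is cut at C1–C2 and C3–C4, which gives ketene 12 (from acid 7 through chloride 11) and 1-methoxyprop-1-yne (10). The methoxyl is brought in with 10. A higher alkoxy homologue of 10 followed by alkoxy exchange would pass through the free vinylogous acid, whose two enol forms alkylate to two isomeric enol ethers and whose strained ring is opened by alcohols.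

**10 to 8.** Alkyne 10 goes back to chloroacetal 8 by elimination and C-methylation.

**7 to 6 to 5.** These are changes of oxidation level only. The three carbons of the allyl group of 5 become the bridge CH2, D1 and D2, so the bridge is in place before ring D exists.

**5 to 4 to 3 to 1 and 2.** The C8–C bond is traced to an aromatic Claisen rearrangement of allyl ether 3, made from 1 and allyl bromide (2). This uses the inherent bias of the 7-oxygenated chromenone toward C8 and needs no halogenation of ring A.

## Alternatives that were turned down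

**Alternative 1: aryne insertion for the vicinal hydroxyl and acyl groups.** The cuts are D2–O and D3–C(=O). A fluoride source would release the D2–D3 aryne from ortho-silylaryl triflate A2, the carboxylate of acid A3 would add at D2, and the aryl anion at D3 would take the acyl group to give A1. In its favour, hydroxyl and ketone arrive together, ortho to each other, under mild non-acidic conditions; on that point it is stronger than the chosen route, which needs a separate acid-mediated acylation (step 11). Against it, A2 is itself a fully substituted benzene, so the real problem, the order of six substituents, is only moved back. The aryne is also flanked by the bulky benzylic group at D1 and an alkoxy group at D4: the alkoxy group steers the oxygen nucleophile to D2, the crowding at D1 steers it to D3, and the two effects oppose each other. After A1 the whole pyranone still has to be built on the ring A precursor in the presence of an enolisable dihydrochalcone ketone. The chosen route instead fixes the ring D pattern through the connectivity of 13 and 17 and takes rings A to C ready-made from 1.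

**Alternative 2: late Algar–Flynn–Oyamada closure of ring C.** The cuts are O1–C2 and C3–OH. Alkaline peroxide would epoxidise chalcone A5, and the one free ortho phenoxide would open the epoxide to give A4, two acetal cleavages from 27. In its favour it is the textbook flavonol synthesis and ends very close to the target, closer than 22 is. Against it, A5 carries an alkoxy group at the ring A position ortho to the carbonyl on the side away from the free phenol, a pattern that is known to divert this reaction toward aurones. Ring D would be exposed to alkaline peroxide with free phenols and an aryl ketone between two hydroxyls, which invites Dakin-type cleavage and phenol oxidation. Making A5 also needs an aldol condensation that must distinguish two enolisable aryl ketones. In the chosen route no oxidant is used once the electron-rich ring D exists.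

**Alternative 3: ring A grown last on a 4-pyranone.** The cut is C5–C6. An alkoxide base would convert the methyl ketone of pyranone keto ester A7 into its enolate, which attacks the neighbouring ester and, after loss of alkoxide and enolisation, gives flavone A6. In its favour the C8 substituent is placed by construction, so there is no C6/C8 question at all; here it is stronger than the Claisen rearrangement of step 2. Against it, A6 has no oxygen at C3, so the 3-hydroxyl would have to be introduced on a late intermediate that holds free phenols and a ketone. A7 needs a long synthesis of a tetrasubstituted pyranone, and the base meets three enolisable positions. The hexasubstituted ring D must still be made separately before any of this. The chosen route starts from a flavonol that already has the 3-hydroxyl and spends its steps on ring D only.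

Key step: step 9

Remarks on the chemistry: alkynes 10 and 17 are not assumed to be purchasable and are made in steps 6 and 8. Compounds 13, 19 and 21 are racemates whose stereocentres vanish before 22.

## Route

Step 1
Reactants: 1 kaempferide (3,5,7-trihydroxy-2-(4-methoxyphenyl)-4H-chromen-4-one); 2 allyl bromide
Product: 3 7-O-allylkaempferide (3,5-dihydroxy-2-(4-methoxyphenyl)-7-(prop-2-en-1-yloxy)-4H-chromen-4-one)
Conditions: K2CO3 (1.1 equiv), DMF, 0 °C → rt
Reagents that add atoms: none
Why: Williamson ether synthesis; the 7-hydroxyl is the most acidic phenol (vinylogous to the C4 carbonyl) and is not held in a hydrogen bond to that carbonyl as the 3- and 5-hydroxyls are, so one equivalent of halide should alkylate it first.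

Step 2
Reactants: 3 7-O-allylkaempferide
Product: 4 8-allylkaempferide (3,5,7-trihydroxy-2-(4-methoxyphenyl)-8-(prop-2-en-1-yl)-4H-chromen-4-one)
Conditions: PhNEt2, 200 °C, argon
Reagents that add atoms: none
Why: Aromatic Claisen rearrangement ([3,3]-sigmatropic shift, then enolisation); migration to C8 is expected to prevail as in 7-allyloxychromenones and 7-allyloxycoumarins, where the C7–C8 bond has more double-bond character than C6–C7, and any C6 isomer is removed at this stage.

Step 3
Reactants: 4 8-allylkaempferide
Product: 5 3,5,7-tris(benzyloxy)-2-(4-methoxyphenyl)-8-(prop-2-en-1-yl)-4H-chromen-4-one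
Conditions: BnBr (4.5 equiv), K2CO3 (6 equiv), DMF, 70 °C
Reagents that add atoms: benzyl bromide, BrCc1ccccc1
Why: Williamson etherification of all three hydroxyls, the chelated 5-hydroxyl needing excess reagent and heat; benzyl survives every later step and is removed at the end without touching the methyl ethers.

Step 4
Reactants: 5 3,5,7-tris(benzyloxy)-2-(4-methoxyphenyl)-8-(prop-2-en-1-yl)-4H-chromen-4-one
Product: 6 3,5,7-tris(benzyloxy)-8-(3-hydroxypropyl)-2-(4-methoxyphenyl)-4H-chromen-4-one
Conditions: 9-BBN (1.5 equiv), THF, 0 °C → rt; then aq. NaOH, 30% H2O2, 0 °C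
Reagents that add atoms: hydrogen peroxide, OO
Why: Anti-Markovnikov hydroboration–oxidation; the hindered dialkylborane adds only to the terminal alkene and does not reduce the vinylogous ester carbonyl of the chromenone, and cold alkaline peroxide oxidises the C–B bond.

Step 5
Reactants: 6 3,5,7-tris(benzyloxy)-8-(3-hydroxypropyl)-2-(4-methoxyphenyl)-4H-chromen-4-one
Product: 7 3-[3,5,7-tris(benzyloxy)-2-(4-methoxyphenyl)-4-oxo-4H-chromen-8-yl]propanoic acid
Conditions: TEMPO (0.2 equiv), PhI(OAc)2 (2.5 equiv), MeCN–H2O (1:1), rt
Reagents that add atoms: water, O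
Why: Nitroxyl-catalysed oxidation of the primary alcohol through the aldehyde hydrate to the acid; the oxoammonium ion is selective for the alcohol and should leave the benzyl ethers and the alkoxy-substituted rings alone.

Step 6
Reactants: 8 2-chloro-1,1-dimethoxyethane (chloroacetaldehyde dimethyl acetal)
Product: 10 1-methoxyprop-1-yne, via sodium methoxyethynide 9 (not isolated)
Conditions: NaNH2 (3.1 equiv), liquid NH3, −35 °C; then MeI (1.0 equiv), −35 °C; distillation
Reagents that add atoms: iodomethane, CI
Why: Amide base removes methanol and HCl from the chloroacetal and deprotonates the alkoxyacetylene, and the sodium acetylide is C-methylated in the same flask; this is the standard route to 1-alkoxyalk-1-ynes.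

Step 7
Reactants: 7 3-[3,5,7-tris(benzyloxy)-2-(4-methoxyphenyl)-4-oxo-4H-chromen-8-yl]propanoic acid; 10 1-methoxyprop-1-yne
Product: 13 racemic 4-{[3,5,7-tris(benzyloxy)-2-(4-methoxyphenyl)-4-oxo-4H-chromen-8-yl]methyl}-3-methoxy-2-methylcyclobut-2-en-1-one, via acid chloride 11 (not isolated), via aldoketene 12 (not isolated)
Conditions: Me2C=C(Cl)NMe2 (1.2 equiv), CH2Cl2, 0 °C → rt; then slow addition to 10 (5 equiv), Et3N (1.5 equiv), CH2Cl2, rt → 40 °C
Reagents that add atoms: none
Why: Neutral conversion of the acid into its chloride, dehydrochlorination to the monosubstituted ketene, and ketene–ynol ether [2+2] cycloaddition, in which the methyl-bearing alkyne carbon (nucleophilic, β to oxygen) bonds to the ketene carbonyl carbon and the methoxy-bearing carbon to the ketene α-carbon. Slow addition and excess 10 hold back ketene dimerisation; the C4 stereocentre forms as a racemate and is lost in step 9.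

Step 8
Reactants: 14 acetylene
Product: 17 (triisopropylsilyloxy)ethyne, via lithium acetylide 15 (not isolated), via lithium ethynolate 16 (not isolated)
Conditions: n-BuLi (1.0 equiv), THF, −78 °C; t-BuOOH (1.0 equiv), LiN(SiMe3)2 (1.0 equiv), THF, −78 → 0 °C; i-Pr3SiOTf (1.0 equiv), −78 °C
Reagents that add atoms: tert-butyl hydroperoxide, CC(C)(C)OO; triisopropylsilyl trifluoromethanesulfonate, CC(C)[Si](OS(=O)(=O)C(F)(F)F)(C(C)C)C(C)C
Why: The acetylide attacks the peroxide oxygen of lithium tert-butyl peroxide to give the ynolate, and the bulky silyl triflate traps it on oxygen; the oxidation–silylation sequence is established for terminal alkynes and is applied here to acetylene itself.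

Step 9
Reactants: 13 racemic 4-{[3,5,7-tris(benzyloxy)-2-(4-methoxyphenyl)-4-oxo-4H-chromen-8-yl]methyl}-3-methoxy-2-methylcyclobut-2-en-1-one; 17 (triisopropylsilyloxy)ethyne
Product: 22 3,5,7-tris(benzyloxy)-8-{[6-hydroxy-2-methoxy-3-methyl-4-(triisopropylsilyloxy)phenyl]methyl}-2-(4-methoxyphenyl)-4H-chromen-4-one, via vinylketene 18 (not isolated), via vinylcyclobutenone 19 (not isolated), via dienylketene 20 (not isolated), via cyclohexadienone 21 (not isolated)
Conditions: 17 (2.5 equiv, two portions), toluene, 80 → 110 °C, sealed tube, argon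
Reagents that add atoms: none
Why: This is a Danheiser benzannulation, a known cascade of four pericyclic steps between a cyclobutenone and a siloxyalkyne, used here with a 3-alkoxycyclobutenone. Heat opens 13 by four-electron conrotatory cleavage of its C1–C4 bond, the C4 substituent turning outward, to vinylketene 18. The ketene C=C of 18 adds 17 in a [2+2] cycloaddition in which the unsubstituted alkyne carbon bonds to the ketene carbonyl carbon and the siloxy carbon to the methyl-bearing carbon, which gives 19 and makes the D2–D3 and D4–D5 bonds. Ring opening of 19 (four-electron, reversible) gives dienylketene 20, and the isomer with the vinyl group cis to the ketenyl group closes ring D by six-electron disrotatory electrocyclisation, re-forming the D1–D2 bond, to 21, which tautomerises to phenol 22. No stereocentre is created, and the one in 13 disappears on ring opening. The selectivity needed is the regiochemistry of the ketene–alkyne addition; the oxygen donor makes the CH carbon of 17 the nucleophile and the ketene carbonyl carbon is the electrophile, so H falls on D3, OSi on D4, CH3 on D5, OCH3 on D6 and the bridge on D1. Outward rotation keeps the CH2 group away from the ketene in 18, so a 1,5-hydrogen shift to a dienal is not open. The bulk of the triisopropylsilyl group slows the oxygen-to-carbon silyl shift of 17 to a silylketene at this temperature.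

Step 10
Reactants: 22 3,5,7-tris(benzyloxy)-8-{[6-hydroxy-2-methoxy-3-methyl-4-(triisopropylsilyloxy)phenyl]methyl}-2-(4-methoxyphenyl)-4H-chromen-4-one
Product: 23 3,5,7-tris(benzyloxy)-8-[(4,6-dihydroxy-2-methoxy-3-methylphenyl)methyl]-2-(4-methoxyphenyl)-4H-chromen-4-one
Conditions: Bu4NF (1.1 equiv), AcOH (1.1 equiv), THF, 0 °C, argon
Reagents that add atoms: none
Why: Fluoride cleavage of the aryl silyl ether; acetic acid buffers the phenoxide so the electron-rich ring is not oxidised, and the benzyl ethers are untouched.

Step 11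
Reactants: 23 3,5,7-tris(benzyloxy)-8-[(4,6-dihydroxy-2-methoxy-3-methylphenyl)methyl]-2-(4-methoxyphenyl)-4H-chromen-4-one; 24 3-(4-hydroxyphenyl)propanenitrile
Product: 26 3,5,7-tris(benzyloxy)-8-({2,4-dihydroxy-3-[3-(4-hydroxyphenyl)propanoyl]-6-methoxy-5-methylphenyl}methyl)-2-(4-methoxyphenyl)-4H-chromen-4-one, via ketiminium chloride 25 (not isolated)
Conditions: ZnCl2 (2 equiv), dry HCl, Et2O–1,4-dioxane, 0 °C; then H2O–THF, 60 °C
Reagents that add atoms: water, O
Why: Houben–Hoesch acylation; the electrophile formed from 24, HCl and ZnCl2 attacks D3, the only unsubstituted carbon of ring D, ortho to both hydroxyls and para to the methoxyl, and the ketiminium salt is then hydrolysed to the ketone. C6 of ring A should stay untouched because the pyranone is protonated in this medium, and the phenol ring of 24 is far less nucleophilic than ring D.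

Step 12
Reactants: 26 3,5,7-tris(benzyloxy)-8-({2,4-dihydroxy-3-[3-(4-hydroxyphenyl)propanoyl]-6-methoxy-5-methylphenyl}methyl)-2-(4-methoxyphenyl)-4H-chromen-4-one
Product: 27 4'''-hydroxytrianguletin
Conditions: H2 (1 atm), 10% Pd/C, EtOAc–MeOH, rt
Reagents that add atoms: none
Why: Hydrogenolysis of the three benzyl ethers; the chromenone C2–C3 double bond, the hydrogen-bonded aryl ketone, the diarylmethane and both methyl ethers are expected to survive at atmospheric pressure.

## Compound list

1 | kaempferide | COc1ccc(-c2oc3cc(O)cc(O)c3c(=O)c2O)cc1 | starting material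
2 | allyl bromide | C=CCBr | starting material
3 | 7-O-allylkaempferide | COc1ccc(-c2oc3cc(OCC=C)cc(O)c3c(=O)c2O)cc1 | intermediate
4 | 8-allylkaempferide | COc1ccc(-c2oc3c(CC=C)c(O)cc(O)c3c(=O)c2O)cc1 | intermediate
5 | 3,5,7-tris(benzyloxy)-2-(4-methoxyphenyl)-8-(prop-2-en-1-yl)-4H-chromen-4-one | COc1ccc(-c2oc3c(CC=C)c(OCc4ccccc4)cc(OCc4ccccc4)c3c(=O)c2OCc2ccccc2)cc1 | intermediate
6 | 3,5,7-tris(benzyloxy)-8-(3-hydroxypropyl)-2-(4-methoxyphenyl)-4H-chromen-4-one | COc1ccc(-c2oc3c(CCCO)c(OCc4ccccc4)cc(OCc4ccccc4)c3c(=O)c2OCc2ccccc2)cc1 | intermediate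
7 | 3-[3,5,7-tris(benzyloxy)-2-(4-methoxyphenyl)-4-oxo-4H-chromen-8-yl]propanoic acid | COc1ccc(-c2oc3c(CCC(=O)O)c(OCc4ccccc4)cc(OCc4ccccc4)c3c(=O)c2OCc2ccccc2)cc1 | intermediate
8 | 2-chloro-1,1-dimethoxyethane | COC(CCl)OC | starting material
9 | sodium methoxyethynide | [Na+].[C-]#COC | intermediate
10 | 1-methoxyprop-1-yne | CC#COC | intermediate
11 | 3-[3,5,7-tris(benzyloxy)-2-(4-methoxyphenyl)-4-oxo-4H-chromen-8-yl]propanoyl chloride | COc1ccc(-c2oc3c(CCC(=O)Cl)c(OCc4ccccc4)cc(OCc4ccccc4)c3c(=O)c2OCc2ccccc2)cc1 | intermediate
12 | 3-[3,5,7-tris(benzyloxy)-2-(4-methoxyphenyl)-4-oxo-4H-chromen-8-yl]prop-1-en-1-one (aldoketene) | COc1ccc(-c2oc3c(CC=C=O)c(OCc4ccccc4)cc(OCc4ccccc4)c3c(=O)c2OCc2ccccc2)cc1 | intermediate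
13 | racemic 4-{[3,5,7-tris(benzyloxy)-2-(4-methoxyphenyl)-4-oxo-4H-chromen-8-yl]methyl}-3-methoxy-2-methylcyclobut-2-en-1-one | COC1=C(C)C(=O)C1Cc1c(OCc2ccccc2)cc(OCc2ccccc2)c2c(=O)c(OCc3ccccc3)c(-c3ccc(OC)cc3)oc12 | intermediate
14 | acetylene | C#C | starting material
15 | lithium acetylide | [Li+].[C-]#C | intermediate
16 | lithium ethynolate | [Li+].[O-]C#C | intermediate
17 | (triisopropylsilyloxy)ethyne | C#CO[Si](C(C)C)(C(C)C)C(C)C | intermediate
18 | vinylketene: 3-methoxy-2-methyl-5-[3,5,7-tris(benzyloxy)-2-(4-methoxyphenyl)-4-oxo-4H-chromen-8-yl]penta-1,3-dien-1-one, CH2 group trans to the ketene-bearing carbon (3Z) | O=C=C(C)/C(OC)=C/Cc1c(OCc2ccccc2)cc(OCc2ccccc2)c2c(=O)c(OCc3ccccc3)c(-c3ccc(OC)cc3)oc12 | intermediate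
19 | racemic 4-{(Z)-1-methoxy-3-[3,5,7-tris(benzyloxy)-2-(4-methoxyphenyl)-4-oxo-4H-chromen-8-yl]prop-1-en-1-yl}-4-methyl-3-(triisopropylsilyloxy)cyclobut-2-en-1-one | O=C1C=C(O[Si](C(C)C)(C(C)C)C(C)C)C1(C)/C(OC)=C/Cc1c(OCc2ccccc2)cc(OCc2ccccc2)c2c(=O)c(OCc3ccccc3)c(-c3ccc(OC)cc3)oc12 | intermediate
20 | dienylketene: (3E,5Z)-5-methoxy-4-methyl-3-(triisopropylsilyloxy)-7-[3,5,7-tris(benzyloxy)-2-(4-methoxyphenyl)-4-oxo-4H-chromen-8-yl]hepta-1,3,5-trien-1-one, vinyl group cis to the ketenyl group | O=C=C/C(O[Si](C(C)C)(C(C)C)C(C)C)=C(C)\C(OC)=C\Cc1c(OCc2ccccc2)cc(OCc2ccccc2)c2c(=O)c(OCc3ccccc3)c(-c3ccc(OC)cc3)oc12 | intermediate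
21 | racemic 6-{[3,5,7-tris(benzyloxy)-2-(4-methoxyphenyl)-4-oxo-4H-chromen-8-yl]methyl}-5-methoxy-4-methyl-3-(triisopropylsilyloxy)cyclohexa-2,4-dien-1-one | O=C1C=C(O[Si](C(C)C)(C(C)C)C(C)C)C(C)=C(OC)C1Cc1c(OCc2ccccc2)cc(OCc2ccccc2)c2c(=O)c(OCc3ccccc3)c(-c3ccc(OC)cc3)oc12 | intermediate
22 | 3,5,7-tris(benzyloxy)-8-{[6-hydroxy-2-methoxy-3-methyl-4-(triisopropylsilyloxy)phenyl]methyl}-2-(4-methoxyphenyl)-4H-chromen-4-one | COc1c(C)c(O[Si](C(C)C)(C(C)C)C(C)C)cc(O)c1Cc1c(OCc2ccccc2)cc(OCc2ccccc2)c2c(=O)c(OCc3ccccc3)c(-c3ccc(OC)cc3)oc12 | intermediate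
23 | 3,5,7-tris(benzyloxy)-8-[(4,6-dihydroxy-2-methoxy-3-methylphenyl)methyl]-2-(4-methoxyphenyl)-4H-chromen-4-one | COc1c(C)c(O)cc(O)c1Cc1c(OCc2ccccc2)cc(OCc2ccccc2)c2c(=O)c(OCc3ccccc3)c(-c3ccc(OC)cc3)oc12 | intermediate
24 | 3-(4-hydroxyphenyl)propanenitrile | N#CCCc1ccc(O)cc1 | starting material
25 | ketiminium chloride of 26 (C=NH2+ in place of C=O at D3) | COc1c(C)c(O)c(C(=[NH2+])CCc2ccc(O)cc2)c(O)c1Cc1c(OCc2ccccc2)cc(OCc2ccccc2)c2c(=O)c(OCc3ccccc3)c(-c3ccc(OC)cc3)oc12.[Cl-] | intermediate
26 | 3,5,7-tris(benzyloxy)-8-({2,4-dihydroxy-3-[3-(4-hydroxyphenyl)propanoyl]-6-methoxy-5-methylphenyl}methyl)-2-(4-methoxyphenyl)-4H-chromen-4-one | COc1c(C)c(O)c(C(=O)CCc2ccc(O)cc2)c(O)c1Cc1c(OCc2ccccc2)cc(OCc2ccccc2)c2c(=O)c(OCc3ccccc3)c(-c3ccc(OC)cc3)oc12 | intermediate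
27 | 4'''-hydroxytrianguletin | COc1ccc(-c2oc3c(Cc4c(O)c(C(=O)CCc5ccc(O)cc5)c(O)c(C)c4OC)c(O)cc(O)c3c(=O)c2O)cc1 | target

Total step count: 12. Longest linear sequence: 10 steps (steps 1, 2, 3, 4, 5, 7, 9, 10, 11, 12); steps 6 and 8 make the two alkynes.

## Steps least certain to work

**Step 9 (key step).** The methoxyl on the cyclobutenone double bond stabilises 13 as a vinylogous ester, so the first ring opening may need more heat than 17 tolerates. Most likely to go wrong are loss of the alkyne by silyl migration from oxygen to carbon and acylation of the product phenol by vinylketene still present. The fallback gives up the annulation and joins the two halves by a Mannich base and ortho-quinone methide alkylation. It sets out from 1 (with 24 for the other half) and comes back at 27. Aminomethylation of 1 at C8 (HCHO, Me2NH, EtOH, rt) gives 8-[(dimethylamino)methyl]kaempferide F1. Houben–Hoesch acylation of purchased 2-methylbenzene-1,3,5-triol with 24 gives 1-(2,4,6-trihydroxy-3-methylphenyl)-3-(4-hydroxyphenyl)propan-1-one F2. Its hydroxyl para to the carbonyl, the one acidic hydroxyl not chelated, is methylated (Me2SO4, one equivalent, K2CO3, acetone) to 1-(2,6-dihydroxy-4-methoxy-3-methylphenyl)-3-(4-hydroxyphenyl)propan-1-one F3. Heating F1 with F3 in 1,4-dioxane expels the amine, and the quinone methide is captured by the single free ring carbon of F3, which gives 27 without protecting groups.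

**Step 8.** The parent ynolate is ambident and less hindered at carbon than its substituted relatives, so silylation at carbon to a silylketene may compete; the monolithium acetylide may also disproportionate on warming before it is oxidised. The fallback puts silicon on oxygen first and forms the triple bond by elimination. It sets out from 8 and comes back at 17. Acid hydrolysis of 8 and drying gives chloroacetaldehyde F4; i-Pr3SiOTf and Et3N in CH2Cl2 give [(Z)-2-chloroethenyl]oxy-tri(propan-2-yl)silane F5; LiN(i-Pr)2 (2.2 equiv, THF, −78 °C) removes HCl, and protonation on work-up gives 17.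

**Step 7.** The monosubstituted ketene 12 may dimerise faster than it adds the volatile ynol ether, and the vinylogous ester 13 may hydrolyse on purification. The fallback avoids both the ketene and the four-membered ring and makes vinylketene 18 by 1,4-dehydrochlorination. It sets out from 7 and comes back at 22.
- Activation of 7 with carbonyldiimidazole and acylation of the magnesium salt of monomethyl methylmalonate, with loss of CO2, gives methyl 2-methyl-3-oxo-5-[3,5,7-tris(benzyloxy)-2-(4-methoxyphenyl)-4-oxo-4H-chromen-8-yl]pentanoate F6.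
- HC(OMe)3 with catalytic H2SO4 in MeOH gives methyl 3-methoxy-2-methyl-5-[3,5,7-tris(benzyloxy)-2-(4-methoxyphenyl)-4-oxo-4H-chromen-8-yl]pent-2-enoate F7 as an E/Z mixture.
- LiOH in aqueous THF gives 3-methoxy-2-methyl-5-[3,5,7-tris(benzyloxy)-2-(4-methoxyphenyl)-4-oxo-4H-chromen-8-yl]pent-2-enoic acid F8.
- Me2C=C(Cl)NMe2 gives 3-methoxy-2-methyl-5-[3,5,7-tris(benzyloxy)-2-(4-methoxyphenyl)-4-oxo-4H-chromen-8-yl]pent-2-enoyl chloride F9.
- Et3N removes the γ-hydrogen of F9 at room temperature in the presence of 17, which generates 18 without heating; warming the adduct 19 then carries the cascade through 20 and 21 to 22.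

**Step 11.** Attack of the electrophile on phenolic oxygen in place of D3, attack at C6 of ring A, or acid cleavage of the 5-benzyl ether followed by benzylation of ring D may lower the efficiency. The fallback forms the ketone from an isolated aryl ester. It sets out from 22 and comes back at 27. Esterification of the D2 hydroxyl of 22 with 3-[4-(benzyloxy)phenyl]propanoic acid A3 (dicyclohexylcarbodiimide, 4-(dimethylamino)pyridine, CH2Cl2) gives 2-{[3,5,7-tris(benzyloxy)-2-(4-methoxyphenyl)-4-oxo-4H-chromen-8-yl]methyl}-3-methoxy-4-methyl-5-(triisopropylsilyloxy)phenyl 3-[4-(benzyloxy)phenyl]propanoate F10. A Fries rearrangement (TiCl4, CH2Cl2, 0 °C) moves the acyl group to D3, the one free ortho carbon, and gives the D4-silylated, tetra-O-benzylated dihydrochalcone F11. Bu4NF gives the tetra-O-benzyl ether of 27, F12, and hydrogenolysis over Pd/C gives 27.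

**Step 2.** Poor discrimination between C8 and C6 in the sigmatropic shift would cost material and require a separation of isomers. The fallback fixes C8 by halogenation of the fully etherified flavonol. It sets out from 1 and comes back at 5. Benzylation of 1 (BnBr, K2CO3, DMF, 70 °C) gives 3,5,7-tris(benzyloxy)-2-(4-methoxyphenyl)-4H-chromen-4-one F13. Iodination with I2 and CF3CO2Ag in CH2Cl2, which goes to C8 when the 5-oxygen is alkylated, gives 3,5,7-tris(benzyloxy)-8-iodo-2-(4-methoxyphenyl)-4H-chromen-4-one F14. Stille coupling with allyltributylstannane (Pd(PPh3)4, DMF, 90 °C) gives 5.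

## Further compounds

F1 | step 9 | 8-[(dimethylamino)methyl]kaempferide | COc1ccc(-c2oc3c(CN(C)C)c(O)cc(O)c3c(=O)c2O)cc1
F2 | step 9 | 1-(2,4,6-trihydroxy-3-methylphenyl)-3-(4-hydroxyphenyl)propan-1-one | Cc1c(O)cc(O)c(C(=O)CCc2ccc(O)cc2)c1O
F3 | step 9 | 1-(2,6-dihydroxy-4-methoxy-3-methylphenyl)-3-(4-hydroxyphenyl)propan-1-one | COc1cc(O)c(C(=O)CCc2ccc(O)cc2)c(O)c1C
F4 | step 8 | chloroacetaldehyde | O=CCCl
F5 | step 8 | [(Z)-2-chloroethenyl]oxy-tri(propan-2-yl)silane | Cl/C=C\O[Si](C(C)C)(C(C)C)C(C)C
F6 | step 7 | racemic methyl 2-methyl-3-oxo-5-[3,5,7-tris(benzyloxy)-2-(4-methoxyphenyl)-4-oxo-4H-chromen-8-yl]pentanoate | COC(=O)C(C)C(=O)CCc1c(OCc2ccccc2)cc(OCc2ccccc2)c2c(=O)c(OCc3ccccc3)c(-c3ccc(OC)cc3)oc12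
F7 | step 7 | methyl 3-methoxy-2-methyl-5-[3,5,7-tris(benzyloxy)-2-(4-methoxyphenyl)-4-oxo-4H-chromen-8-yl]pent-2-enoate (E/Z mixture) | COC(=O)C(C)=C(OC)CCc1c(OCc2ccccc2)cc(OCc2ccccc2)c2c(=O)c(OCc3ccccc3)c(-c3ccc(OC)cc3)oc12
F8 | step 7 | 3-methoxy-2-methyl-5-[3,5,7-tris(benzyloxy)-2-(4-methoxyphenyl)-4-oxo-4H-chromen-8-yl]pent-2-enoic acid (E/Z mixture) | OC(=O)C(C)=C(OC)CCc1c(OCc2ccccc2)cc(OCc2ccccc2)c2c(=O)c(OCc3ccccc3)c(-c3ccc(OC)cc3)oc12
F9 | step 7 | 3-methoxy-2-methyl-5-[3,5,7-tris(benzyloxy)-2-(4-methoxyphenyl)-4-oxo-4H-chromen-8-yl]pent-2-enoyl chloride (E/Z mixture) | ClC(=O)C(C)=C(OC)CCc1c(OCc2ccccc2)cc(OCc2ccccc2)c2c(=O)c(OCc3ccccc3)c(-c3ccc(OC)cc3)oc12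
F10 | step 11 | 2-{[3,5,7-tris(benzyloxy)-2-(4-methoxyphenyl)-4-oxo-4H-chromen-8-yl]methyl}-3-methoxy-4-methyl-5-(triisopropylsilyloxy)phenyl 3-[4-(benzyloxy)phenyl]propanoate | COc1c(C)c(O[Si](C(C)C)(C(C)C)C(C)C)cc(OC(=O)CCc2ccc(OCc3ccccc3)cc2)c1Cc1c(OCc2ccccc2)cc(OCc2ccccc2)c2c(=O)c(OCc3ccccc3)c(-c3ccc(OC)cc3)oc12
F11 | step 11 | 3,5,7-tris(benzyloxy)-8-({3-{3-[4-(benzyloxy)phenyl]propanoyl}-2-hydroxy-6-methoxy-5-methyl-4-(triisopropylsilyloxy)phenyl}methyl)-2-(4-methoxyphenyl)-4H-chromen-4-one | COc1c(C)c(O[Si](C(C)C)(C(C)C)C(C)C)c(C(=O)CCc2ccc(OCc3ccccc3)cc2)c(O)c1Cc1c(OCc2ccccc2)cc(OCc2ccccc2)c2c(=O)c(OCc3ccccc3)c(-c3ccc(OC)cc3)oc12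
F12 | step 11 | 3,5,7-tris(benzyloxy)-8-({3-{3-[4-(benzyloxy)phenyl]propanoyl}-2,4-dihydroxy-6-methoxy-5-methylphenyl}methyl)-2-(4-methoxyphenyl)-4H-chromen-4-one | COc1c(C)c(O)c(C(=O)CCc2ccc(OCc3ccccc3)cc2)c(O)c1Cc1c(OCc2ccccc2)cc(OCc2ccccc2)c2c(=O)c(OCc3ccccc3)c(-c3ccc(OC)cc3)oc12
F13 | step 2 | 3,5,7-tris(benzyloxy)-2-(4-methoxyphenyl)-4H-chromen-4-one | COc1ccc(-c2oc3cc(OCc4ccccc4)cc(OCc4ccccc4)c3c(=O)c2OCc2ccccc2)cc1
F14 | step 2 | 3,5,7-tris(benzyloxy)-8-iodo-2-(4-methoxyphenyl)-4H-chromen-4-one | COc1ccc(-c2oc3c(I)c(OCc4ccccc4)cc(OCc4ccccc4)c3c(=O)c2OCc2ccccc2)cc1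
A1 | alternative 1 | protected dihydrochalcone with free D2 hydroxyl, carrying the ring A precursor at D1 | COc1c(C)c(OCc2ccccc2)c(C(=O)CCc2ccc(OCc3ccccc3)cc2)c(O)c1Cc1c(OCOC)cc(OCc2ccccc2)cc1OCc1ccccc1
A2 | alternative 1 | ortho-silylaryl triflate (D2 triflate, D3 trimethylsilyl) with the same D1, D4, D5 and D6 substituents | COc1c(C)c(OCc2ccccc2)c([Si](C)(C)C)c(OS(=O)(=O)C(F)(F)F)c1Cc1c(OCOC)cc(OCc2ccccc2)cc1OCc1ccccc1
A3 | alternative 1 | 3-[4-(benzyloxy)phenyl]propanoic acid | OC(=O)CCc1ccc(OCc2ccccc2)cc1
A4 | alternative 2 | 5,7-bis(methoxymethyl) ether of the target | COc1ccc(-c2oc3c(Cc4c(O)c(C(=O)CCc5ccc(O)cc5)c(O)c(C)c4OC)c(OCOC)cc(OCOC)c3c(=O)c2O)cc1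
A5 | alternative 2 | (E)-chalcone with one free ortho hydroxyl, two methoxymethyl ethers and the ring D benzyl group | COc1ccc(/C=C/C(=O)c2c(OCOC)cc(OCOC)c(Cc3c(O)c(C(=O)CCc4ccc(O)cc4)c(O)c(C)c3OC)c2O)cc1
A6 | alternative 3 | 5,7-dihydroxy-4'-methoxyflavone carrying the benzyl-protected dihydrochalcone benzyl group at C8 | COc1ccc(-c2cc(=O)c3c(O)cc(O)c(Cc4c(OCc5ccccc5)c(C(=O)CCc5ccc(OCc6ccccc6)cc5)c(OCc5ccccc5)c(C)c4OC)c3o2)cc1
A7 | alternative 3 | racemic methyl 6-(4-methoxyphenyl)-4-oxo-2-[1-(protected ring D)-3-oxobutan-2-yl]-4H-pyran-3-carboxylate | COC(=O)c1c(C(Cc2c(OCc3ccccc3)c(C(=O)CCc3ccc(OCc4ccccc4)cc3)c(OCc3ccccc3)c(C)c2OC)C(C)=O)oc(-c2ccc(OC)cc2)cc1=O
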